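**Retrosynthetic overview**

- The strategy rests on ring B, numbered from the bridge: carbon 1 bridge CH2, carbon 2 OH, carbon 3 CH3, carbon 4 OH, carbon 5 acetyl, carbon 6 OCH3. It is hexasubstituted, with three meta-related oxygens of which only the one on carbon 6 is methylated, and carbon groups on carbons 1 and 3. Ring A (carbon 1 OCH3, carbon 2 H, carbon 3 OH, carbon 4 bridge CH2, carbon 5 OH, carbon 6 acetyl) stays symmetric about the axis through its carbons 1 and 4 until its acetyl group is added.
- Last disconnection: both aryl–acetyl bonds (ring A carbon 6 and ring B carbon 5), by twofold Houben–Hoesch acylation of the tetraphenol. This follows O-methylation at ring B carbon 6, desilylation at ring B carbon 2 and hydrogenolysis of three benzyl ethers.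
- Key disconnection: ring B, by benzannulation of 3-(benzyloxy)-2-methylcyclobutenone with a (triisopropylsilyl)oxyalkyne that carries the ring A benzyl unit. The [2+2] step forms the bonds between ring B carbons 6 and 1 and between carbons 2 and 3, and a six-electron electrocyclisation closes the ring between carbons 5 and 6. The three oxygens emerge as free OH (carbon 6), silyl ether (carbon 2) and benzyl ether (carbon 4).
- Siloxyalkyne: from 2,4,6-trimethoxybenzaldehyde by ortho-demethylation, benzylation, ethynylation, ionic deoxygenation and acetylide oxidation/silylation. Cyclobutenone: from acetyl chloride and 1-ethoxyprop-1-yne.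
- Ring order: ring A is bought; ring B is the only ring formed (step 9).

Key step: step 9

Remark on the chemistry: the two open carbons of ring A are equivalent by symmetry until the last step, so acetylation at either gives the same compound; the propargylic alcohol and the 4-vinylcyclobutenone intermediate are racemic, and neither stereocentre is present in the target, which has none.

**Route**

Step 1
Reactants: 1 2,4,6-trimethoxybenzaldehyde
Product: 2 2,6-dihydroxy-4-methoxybenzaldehyde
Conditions: AlCl3 (excess), CH2Cl2, 0 °C → reflux; aq HCl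
Reagents that add atoms: none
Why: Chelation-controlled Lewis acid ether cleavage, in which AlCl3 bound to the formyl oxygen activates only the two flanking methoxy groups, so chloride should demethylate both ortho ethers and leave the para methoxy group in place.

Step 2
Reactants: 2 2,6-dihydroxy-4-methoxybenzaldehyde
Product: 3 2,6-bis(benzyloxy)-4-methoxybenzaldehyde
Conditions: BnBr, K2CO3, DMF, 60 °C
Reagents that add atoms: benzyl bromide, BrCc1ccccc1
Why: Williamson ether synthesis; warming in DMF should alkylate both hydrogen-bonded phenols, and the aldehyde has no enolisable position.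

Step 3
Reactants: 3 2,6-bis(benzyloxy)-4-methoxybenzaldehyde
Product: 4 1-[2,6-bis(benzyloxy)-4-methoxyphenyl]prop-2-yn-1-ol (racemic)
Conditions: HC≡CMgBr, THF, 0 °C → rt; aq NH4Cl
Reagents that add atoms: ethynylmagnesium bromide, C#C[Mg]Br
Why: 1,2-Addition of an alkynyl Grignard reagent to the aldehyde; the carbinol carbon forms without control (racemic) and is removed in step 4.

Step 4
Reactants: 4 1-[2,6-bis(benzyloxy)-4-methoxyphenyl]prop-2-yn-1-ol
Product: 5 1,3-bis(benzyloxy)-5-methoxy-2-(prop-2-yn-1-yl)benzene
Conditions: Et3SiH, CF3CO2H, CH2Cl2, −40 → 0 °C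
Reagents that add atoms: none
Why: Ionic hydrogenation, in which acid ionises the alcohol to a cation stabilised by three alkoxy groups and the alkyne, and excess silane should deliver hydride to the benzylic carbon before the cation can alkylate a second arene.

Step 5
Reactants: 5 1,3-bis(benzyloxy)-5-methoxy-2-(prop-2-yn-1-yl)benzene
Product: 8 {[3-(2,6-bis(benzyloxy)-4-methoxyphenyl)prop-1-yn-1-yl]oxy}tri(propan-2-yl)silane, via lithium acetylide 6 (not isolated), via lithium ynolate 7 (not isolated)
Conditions: LiN(SiMe3)2, THF, −78 °C; t-BuOOLi (from t-BuOOH and LiN(SiMe3)2), −78 → 0 °C; i-Pr3SiOTf, −78 °C → rt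
Reagents that add atoms: tert-butyl hydroperoxide, CC(C)(C)OO; tri(propan-2-yl)silyl trifluoromethanesulfonate, CC(C)[Si](OS(=O)(=O)C(F)(F)F)(C(C)C)C(C)C
Why: Julia-type oxidation of a lithium acetylide by lithium tert-butyl peroxide to the lithium ynolate, followed by O-silylation, which the bulky triisopropylsilyl electrophile should favour over C-silylation; the acetylide forms faster than any deprotonation of the benzylic CH2.

Step 6
Reactants: 9 acetyl chloride, 10 1-ethoxyprop-1-yne
Product: 12 3-ethoxy-2-methylcyclobut-2-en-1-one, via ketene 11 (not isolated)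
Conditions: Et3N, Et2O, 0 °C → rt (9 added slowly to 10 and Et3N)
Reagents that add atoms: none
Why: Dehydrochlorination gives ketene, which undergoes [2+2] cycloaddition with the ynol ether; the nucleophilic methyl-bearing alkyne carbon bonds to the ketene carbonyl carbon, so the methyl group ends up on ring carbon 2 and the ethoxy group on ring carbon 3.

Step 7
Reactants: 12 3-ethoxy-2-methylcyclobut-2-en-1-one
Product: 13 3-hydroxy-2-methylcyclobut-2-en-1-one (enol form of 2-methylcyclobutane-1,3-dione)
Conditions: 2 M HCl (aq), THF, 0 °C → rt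
Reagents that add atoms: water, O
Why: Acid hydrolysis of a vinylogous ester by conjugate addition of water and loss of ethanol; cold dilute acid should avoid ring cleavage of the dione.

Step 8
Reactants: 13 3-hydroxy-2-methylcyclobut-2-en-1-one
Product: 14 3-(benzyloxy)-2-methylcyclobut-2-en-1-one
Conditions: BnBr, Ag2O, CH2Cl2, 4 Å MS, rt, dark
Reagents that add atoms: benzyl bromide, BrCc1ccccc1
Why: Silver-assisted O-alkylation of a strongly acidic enol (vinylogous acid); the silver enolate should react at oxygen under neutral, non-nucleophilic conditions, which avoids C-benzylation and ring opening.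

Step 9
Reactants: 14 3-(benzyloxy)-2-methylcyclobut-2-en-1-one, 8 {[3-(2,6-bis(benzyloxy)-4-methoxyphenyl)prop-1-yn-1-yl]oxy}tri(propan-2-yl)silane
Product: 19 5-(benzyloxy)-2-{[2,6-bis(benzyloxy)-4-methoxyphenyl]methyl}-4-methyl-3-{[tri(propan-2-yl)silyl]oxy}phenol, via vinylketene 15 (not isolated), via 4-vinylcyclobutenone 16 (not isolated), via dienylketene 17 (not isolated), via cyclohexa-2,4-dienone 18 (not isolated)
Conditions: PhMe (degassed, 0.5 M), 8 in slight excess, 80 → 110 °C, sealed tube
Reagents that add atoms: none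
Why: Danheiser benzannulation: thermal four-electron electrocyclic opening of 14 gives vinylketene 15, whose ketene C=C adds the electron-rich siloxyalkyne 8 in a [2+2] cycloaddition to give 16, forming the bonds between ring B carbons 6 and 1 and between ring B carbons 2 and 3. Four-electron opening of 16 gives the (3E)-dienylketene 17, which closes ring B by six-electron electrocyclisation between ring B carbons 5 and 6 to the cyclohexadienone 18, and this tautomerises to phenol 19. The closest known reaction type is the annulation of cyclobutenones with (trialkylsilyl)oxyalkynes to resorcinol monosilyl ethers; the 3-benzyloxy group of 14 only adds a third oxygen but is expected to slow the first ring opening, hence the upper temperature. No stereocentre survives, because the quaternary carbon of 16 becomes trigonal on ring opening. The step needs one regiochemical outcome in the [2+2] event, and the polarisation of the ynol ether secures it: its nucleophilic carbon, which carries the arylmethyl group, bonds to the ketene carbonyl carbon, so the bridge carbon becomes ring B carbon 1 next to the free phenol on carbon 6, with silyloxy on carbon 2, methyl on carbon 3 and benzyloxy on carbon 4.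

Step 10
Reactants: 19 5-(benzyloxy)-2-{[2,6-bis(benzyloxy)-4-methoxyphenyl]methyl}-4-methyl-3-{[tri(propan-2-yl)silyl]oxy}phenol
Product: 20 [3-(benzyloxy)-6-{[2,6-bis(benzyloxy)-4-methoxyphenyl]methyl}-5-methoxy-2-methylphenoxy]tri(propan-2-yl)silane
Conditions: MeI, K2CO3, acetone, reflux
Reagents that add atoms: iodomethane, CI
Why: Williamson methylation of the only free phenol (ring B carbon 6); the aryl triisopropylsilyl ether should tolerate K2CO3 in acetone, and it cannot migrate because the two oxygens are meta to each other.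

Step 11
Reactants: 20 [3-(benzyloxy)-6-{[2,6-bis(benzyloxy)-4-methoxyphenyl]methyl}-5-methoxy-2-methylphenoxy]tri(propan-2-yl)silane
Product: 21 3-(benzyloxy)-6-{[2,6-bis(benzyloxy)-4-methoxyphenyl]methyl}-5-methoxy-2-methylphenol
Conditions: Bu4NF, AcOH, THF, 0 °C
Reagents that add atoms: none
Why: Fluoride-mediated cleavage of the aryl silyl ether, buffered with acetic acid so that the electron-rich phenoxide is not left exposed to air oxidation.

Step 12
Reactants: 21 3-(benzyloxy)-6-{[2,6-bis(benzyloxy)-4-methoxyphenyl]methyl}-5-methoxy-2-methylphenol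
Product: 22 4-[(2,6-dihydroxy-4-methoxyphenyl)methyl]-5-methoxy-2-methylbenzene-1,3-diol
Conditions: H2 (1 atm), 10% Pd/C, EtOAc–MeOH, rt
Reagents that add atoms: none
Why: Catalytic hydrogenolysis of three benzyl aryl ethers; the methyl ethers and the diarylmethane C–C bonds should be inert under these mild conditions, and the air-sensitive product is used directly.

Step 13
Reactants: 22 4-[(2,6-dihydroxy-4-methoxyphenyl)methyl]-5-methoxy-2-methylbenzene-1,3-diol
Product: 24 1-{3-[(3-acetyl-2,6-dihydroxy-4-methoxyphenyl)methyl]-4,6-dihydroxy-2-methoxy-5-methylphenyl}ethan-1-one, via bis(ketiminium) dichloride 23 (not isolated)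
Conditions: MeCN, ZnCl2, HCl (g), Et2O, 0 °C → rt; then H2O, 90 °C
Reagents that add atoms: acetonitrile, CC#N; water, O
Why: Twofold Houben–Hoesch acylation, in which each phloroglucinol-type ring is attacked once by the nitrilium electrophile (ring B at its only open carbon, ring A at either of its two equivalent open carbons) and the first ketiminium group deactivates its ring against a second attack; hydrolysis then gives the two aryl ketones.

**Compound list**

1 | 2,4,6-trimethoxybenzaldehyde | COc1cc(OC)c(C=O)c(OC)c1 | starting material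
2 | 2,6-dihydroxy-4-methoxybenzaldehyde | COc1cc(O)c(C=O)c(O)c1 | intermediate
3 | 2,6-bis(benzyloxy)-4-methoxybenzaldehyde | COc1cc(OCc2ccccc2)c(C=O)c(OCc2ccccc2)c1 | intermediate
4 | 1-[2,6-bis(benzyloxy)-4-methoxyphenyl]prop-2-yn-1-ol (racemic) | COc1cc(OCc2ccccc2)c(C(O)C#C)c(OCc2ccccc2)c1 | intermediate
5 | 1,3-bis(benzyloxy)-5-methoxy-2-(prop-2-yn-1-yl)benzene | COc1cc(OCc2ccccc2)c(CC#C)c(OCc2ccccc2)c1 | intermediate
6 | lithium acetylide of 5 | COc1cc(OCc2ccccc2)c(CC#C[Li])c(OCc2ccccc2)c1 | intermediate
7 | lithium 3-[2,6-bis(benzyloxy)-4-methoxyphenyl]prop-1-yn-1-olate | COc1cc(OCc2ccccc2)c(CC#CO[Li])c(OCc2ccccc2)c1 | intermediate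
8 | {[3-(2,6-bis(benzyloxy)-4-methoxyphenyl)prop-1-yn-1-yl]oxy}tri(propan-2-yl)silane | COc1cc(OCc2ccccc2)c(CC#CO[Si](C(C)C)(C(C)C)C(C)C)c(OCc2ccccc2)c1 | intermediate
9 | acetyl chloride | CC(=O)Cl | starting material
10 | 1-ethoxyprop-1-yne | CCOC#CC | starting material
11 | ketene (ethenone) | C=C=O | intermediate
12 | 3-ethoxy-2-methylcyclobut-2-en-1-one | CCOC1=C(C)C(=O)C1 | intermediate
13 | 3-hydroxy-2-methylcyclobut-2-en-1-one | CC1=C(O)CC1=O | intermediate
14 | 3-(benzyloxy)-2-methylcyclobut-2-en-1-one | CC1=C(OCc2ccccc2)CC1=O | intermediate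
15 | 3-(benzyloxy)-2-methylbuta-1,3-dien-1-one (vinylketene) | C=C(OCc1ccccc1)C(C)=C=O | intermediate
16 | 4-[1-(benzyloxy)ethenyl]-2-{[2,6-bis(benzyloxy)-4-methoxyphenyl]methyl}-4-methyl-3-{[tri(propan-2-yl)silyl]oxy}cyclobut-2-en-1-one (racemic) | COc1cc(OCc2ccccc2)c(CC2=C(O[Si](C(C)C)(C(C)C)C(C)C)C(C)(C(=C)OCc3ccccc3)C2=O)c(OCc2ccccc2)c1 | intermediate
17 | (3E)-5-(benzyloxy)-2-{[2,6-bis(benzyloxy)-4-methoxyphenyl]methyl}-4-methyl-3-{[tri(propan-2-yl)silyl]oxy}hexa-1,3,5-trien-1-one (dienylketene) | COc1cc(OCc2ccccc2)c(CC(=C=O)/C(O[Si](C(C)C)(C(C)C)C(C)C)=C(C)\C(=C)OCc2ccccc2)c(OCc2ccccc2)c1 | intermediate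
18 | 5-(benzyloxy)-2-{[2,6-bis(benzyloxy)-4-methoxyphenyl]methyl}-4-methyl-3-{[tri(propan-2-yl)silyl]oxy}cyclohexa-2,4-dien-1-one | COc1cc(OCc2ccccc2)c(CC2=C(O[Si](C(C)C)(C(C)C)C(C)C)C(C)=C(OCc3ccccc3)CC2=O)c(OCc2ccccc2)c1 | intermediate
19 | 5-(benzyloxy)-2-{[2,6-bis(benzyloxy)-4-methoxyphenyl]methyl}-4-methyl-3-{[tri(propan-2-yl)silyl]oxy}phenol | COc1cc(OCc2ccccc2)c(Cc2c(O)cc(OCc3ccccc3)c(C)c2O[Si](C(C)C)(C(C)C)C(C)C)c(OCc2ccccc2)c1 | intermediate
20 | [3-(benzyloxy)-6-{[2,6-bis(benzyloxy)-4-methoxyphenyl]methyl}-5-methoxy-2-methylphenoxy]tri(propan-2-yl)silane | COc1cc(OCc2ccccc2)c(Cc2c(OC)cc(OCc3ccccc3)c(C)c2O[Si](C(C)C)(C(C)C)C(C)C)c(OCc2ccccc2)c1 | intermediate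
21 | 3-(benzyloxy)-6-{[2,6-bis(benzyloxy)-4-methoxyphenyl]methyl}-5-methoxy-2-methylphenol | COc1cc(OCc2ccccc2)c(Cc2c(OC)cc(OCc3ccccc3)c(C)c2O)c(OCc2ccccc2)c1 | intermediate
22 | 4-[(2,6-dihydroxy-4-methoxyphenyl)methyl]-5-methoxy-2-methylbenzene-1,3-diol | COc1cc(O)c(Cc2c(OC)cc(O)c(C)c2O)c(O)c1 | intermediate
23 | bis(ketiminium) dichloride corresponding to 24 (each acetyl C=O replaced by an iminium C=NH2 group, chloride counter-ions) | COc1cc(O)c(Cc2c(O)c(C)c(O)c(C(C)=[NH2+])c2OC)c(O)c1C(C)=[NH2+].[Cl-].[Cl-] | intermediate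
24 | 1-{3-[(3-acetyl-2,6-dihydroxy-4-methoxyphenyl)methyl]-4,6-dihydroxy-2-methoxy-5-methylphenyl}ethan-1-one | COc1cc(O)c(Cc2c(O)c(C)c(O)c(C(C)=O)c2OC)c(O)c1C(C)=O | target

**Step count**

Total steps: 13. Longest linear sequence: 10 steps (steps 1–5, then 9–13); the cyclobutenone branch (steps 6–8) is convergent.

**Steps most likely to fail**

1. Step 9. The push–pull cyclobutenone may open to the vinylketene too slowly, so that thermal silyl shift or decomposition of the siloxyalkyne, or capture of the vinylketene by the product phenol, takes over.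
Fallback: ring B is not built by cycloaddition but taken from a second ring A aldehyde unit, and the two arenes are joined by aryllithium addition. Setting out from 3, NaBH4 reduction in MeOH–THF should give [2,6-bis(benzyloxy)-4-methoxyphenyl]methanol F1. Ionic hydrogenation (Et3SiH, CF3CO2H) should then give 1,3-bis(benzyloxy)-5-methoxy-2-methylbenzene F2. Monobromination with N-bromosuccinimide at low temperature should give 1,3-bis(benzyloxy)-4-bromo-5-methoxy-2-methylbenzene F3, a single regioisomer because the two open carbons of the arene are equivalent. Bromine–lithium exchange with n-BuLi at −78 °C and addition to a second portion of 3 should give [2,6-bis(benzyloxy)-4-methoxyphenyl][2,4-bis(benzyloxy)-6-methoxy-3-methylphenyl]methanol F4. A second ionic hydrogenation should give 1,3-bis(benzyloxy)-4-{[2,6-bis(benzyloxy)-4-methoxyphenyl]methyl}-5-methoxy-2-methylbenzene F5. Hydrogenolysis of its four benzyl ethers (H2, Pd/C) comes back to the route at 22.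

2. Step 13. The second acylation may stall once the mono-ketiminium salt precipitates, and the acid may cause exchange or cleavage of the methylene bridge between the two electron-rich rings.
Fallback: the acyl groups are first attached at oxygen and then moved to carbon. Setting out from 22, peracetylation (Ac2O, pyridine) should give the tetraacetate 2-{[2,4-bis(acetyloxy)-6-methoxy-3-methylphenyl]methyl}-5-methoxy-1,3-phenylene diacetate F6. Fries rearrangement in homogeneous solution (BF3·OEt2, AcOH, 80 °C) should move one acetyl group per ring to the adjacent open carbon and give 4-acetyl-2-{[3-acetyl-6-(acetyloxy)-2-hydroxy-4-methoxyphenyl]methyl}-5-hydroxy-3-methoxy-6-methylphenyl acetate F7. Methanolysis of the two remaining aryl acetates (K2CO3, MeOH) comes back to the route at 24.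

3. Step 6. Ketene may oligomerise or be acylated by acetyl chloride faster than it adds to the ynol ether.
Fallback: the more electrophilic dichloroketene is used and the chlorines are removed afterwards. Setting out from 10, dichloroketene (Cl3CCOCl, Zn–Cu couple, Et2O) should give 4,4-dichloro-3-ethoxy-2-methylcyclobut-2-en-1-one F8. Reductive dechlorination (Zn, AcOH) comes back to the route at 12.

**Further compounds**

F1 | step 9 | [2,6-bis(benzyloxy)-4-methoxyphenyl]methanol | COc1cc(OCc2ccccc2)c(CO)c(OCc2ccccc2)c1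
F2 | step 9 | 1,3-bis(benzyloxy)-5-methoxy-2-methylbenzene | COc1cc(OCc2ccccc2)c(C)c(OCc2ccccc2)c1
F3 | step 9 | 1,3-bis(benzyloxy)-4-bromo-5-methoxy-2-methylbenzene | COc1cc(OCc2ccccc2)c(C)c(OCc2ccccc2)c1Br
F4 | step 9 | [2,6-bis(benzyloxy)-4-methoxyphenyl][2,4-bis(benzyloxy)-6-methoxy-3-methylphenyl]methanol (racemic) | COc1cc(OCc2ccccc2)c(C(O)c2c(OC)cc(OCc3ccccc3)c(C)c2OCc2ccccc2)c(OCc2ccccc2)c1
F5 | step 9 | 1,3-bis(benzyloxy)-4-{[2,6-bis(benzyloxy)-4-methoxyphenyl]methyl}-5-methoxy-2-methylbenzene | COc1cc(OCc2ccccc2)c(Cc2c(OC)cc(OCc3ccccc3)c(C)c2OCc2ccccc2)c(OCc2ccccc2)c1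
F6 | step 13 | 2-{[2,4-bis(acetyloxy)-6-methoxy-3-methylphenyl]methyl}-5-methoxy-1,3-phenylene diacetate | COc1cc(OC(C)=O)c(Cc2c(OC)cc(OC(C)=O)c(C)c2OC(C)=O)c(OC(C)=O)c1
F7 | step 13 | 4-acetyl-2-{[3-acetyl-6-(acetyloxy)-2-hydroxy-4-methoxyphenyl]methyl}-5-hydroxy-3-methoxy-6-methylphenyl acetate | COc1cc(OC(C)=O)c(Cc2c(OC(C)=O)c(C)c(O)c(C(C)=O)c2OC)c(O)c1C(C)=O
F8 | step 6 | 4,4-dichloro-3-ethoxy-2-methylcyclobut-2-en-1-one | CCOC1=C(C)C(=O)C1(Cl)Cl
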